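**Plan**
- Retrosynthesis: remove four benzyl ethers, then cut the C2–aryl bond of the 5,7-dihydroxyflavone half (aryl boronate plus a 5,7-dibenzyloxychromone), then cut C7–C8 and C5–C6 of ring A of the 4'-methoxyflavone half.
- Enabling feature: in the 4'-methoxyflavone half, the ether carbon C8 lies between C7 (OH) and C8a (bonded to O1). C8 can therefore begin as an ArOCH2 group on C2 of a 4-pyranone, with C7 and C6 coming from ethyl acetate and C5 from the ester on pyranone C3.
- The pyranone is cut to a 4-aryloxyacetoacetate and an arylpropioloyl chloride; the ArO–CH2 bond is cut to 4-bromophenol and methyl 4-chloroacetoacetate.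
- Forward order: ether bond, pyranone ring C, ring A by acylation–Dieckmann annulation, benzylation and borylation, oxidative coupling that attaches the second chromone (made separately from trihydroxyacetophenone), global debenzylation.
- Stereochemistry: the target has no stereocentre; the only sp3 methine on the way (in intermediate 9) becomes aromatic C8.

Key step: step 4

Remark: locants C5–C8a refer to the 4'-methoxyflavone half; the Br on the aryloxy ring is carried as a spectator handle for the later aryl–chromone coupling.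

**Step 1**
Reactants: 1 4-bromophenol; 2 methyl 4-chloroacetoacetate
Product: 3 methyl 4-(4-bromophenoxy)-3-oxobutanoate
Conditions: NaH (2.2 equiv), THF–DMF, 0 °C to rt; aq. HCl work-up
Reagents that add atoms: none
Why: Williamson etherification in which the phenoxide displaces the primary chloride next to the ketone while the keto ester is masked as its sodium enolate, as is usual for 4-alkoxy- and 4-aryloxyacetoacetates.

**Step 2**
Reactants: 4 3-(4-methoxyphenyl)propiolic acid
Product: 5 3-(4-methoxyphenyl)prop-2-ynoyl chloride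
Conditions: (COCl)2, DMF (cat.), CH2Cl2, 0 °C to rt; used crude
Reagents that add atoms: oxalyl chloride, ClC(=O)C(=O)Cl
Why: Acid chloride formation through the catalytic chloroiminium (Vilsmeier-type) activation, which is mild enough to leave the aryl alkyne untouched.

**Step 3**
Reactants: 3 methyl 4-(4-bromophenoxy)-3-oxobutanoate; 5 3-(4-methoxyphenyl)prop-2-ynoyl chloride
Product: 7 methyl 2-[(4-bromophenoxy)methyl]-6-(4-methoxyphenyl)-4-oxo-4H-pyran-3-carboxylate, via alkynyl tricarbonyl ester 6 (not isolated)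
Conditions: MgCl2, pyridine, CH2Cl2, 0 °C to rt; aq. HCl wash; DBU (cat.), MeCN, rt
Reagents that add atoms: none
Why: Magnesium-enolate C-acylation of the β-keto ester by the alkynoyl chloride, followed by base-catalysed 6-endo-dig oxa-Michael addition of the ketone enol oxygen to the ynone, the classical route from acetoacetates and arylpropioloyl chlorides to 6-aryl-4-pyranone-3-carboxylates.

**Step 4**
Reactants: 7 methyl 2-[(4-bromophenoxy)methyl]-6-(4-methoxyphenyl)-4-oxo-4H-pyran-3-carboxylate; 8 ethyl acetate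
Product: 10 8-(4-bromophenoxy)-5,7-dihydroxy-2-(4-methoxyphenyl)-4H-chromen-4-one, via methyl ketone 9 (not isolated)
Conditions: LiN(i-Pr)2 (1.1 equiv), THF, –78 °C; 8 (1.2 equiv), –78 to 0 °C; LiN(i-Pr)2 (2.5 equiv), –78 °C to rt; aq. HCl
Reagents that add atoms: none
Why: Proposed new method: LiN(i-Pr)2 removes a proton from the ArOCH2 group of 7, which is vinylogous through C2=C3 to both the C4 ketone and the C3 ester, and the dienolate is acylated by ethyl acetate at this γ-carbon in a Claisen condensation (future C7–C8 bond), the released ethoxide holding ketone 9 as its stabilized enolate. The second charge of amide base deprotonates the acetyl methyl group to an acetoacetate-type 1,3-dianion, whose terminal carbon attacks the adjacent C3 ester (future C5–C6 bond) and expels methoxide. Ring A thus closes in the 6-(enolendo)-exo-trig Dieckmann mode, and the cyclic 1,3-dione fused to the pyranone tautomerizes irreversibly to the 5,7-dihydroxy arene, which drives the whole sequence. The closest known reaction type is the lateral-anion acylation–Dieckmann benzannulation of ortho-toluate esters to 1,3-dihydroxynaphthalenes, together with lateral lithiation–acylation of 2-methyl-4-pyranones; neither has been shown on a 4-pyranone-3-carboxylate. No stereocentre is created; the step needs γ- over α-acylation and carbon over oxygen attack in the closure, secured by the fully substituted α-carbon C3 (acylation there cannot be driven by enolate formation) and by the carbon-centred dianion, while the 8-aryloxy pattern is fixed by connectivity because the ether carbon is bonded to the pyranone carbon that bears the ring oxygen.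

**Step 5**
Reactants: 10 8-(4-bromophenoxy)-5,7-dihydroxy-2-(4-methoxyphenyl)-4H-chromen-4-one
Product: 11 5,7-bis(benzyloxy)-8-(4-bromophenoxy)-2-(4-methoxyphenyl)-4H-chromen-4-one
Conditions: BnBr (3 equiv), K2CO3, n-Bu4NI (cat.), DMF, 70 °C
Reagents that add atoms: benzyl bromide, BrCc1ccccc1
Why: Williamson O-benzylation, with excess halide, iodide catalysis and heat to carry the hydrogen-bonded 5-OH through as well as the 7-OH.

**Step 6**
Reactants: 11 5,7-bis(benzyloxy)-8-(4-bromophenoxy)-2-(4-methoxyphenyl)-4H-chromen-4-one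
Product: 12 5,7-bis(benzyloxy)-2-(4-methoxyphenyl)-8-[4-(4,4,5,5-tetramethyl-1,3,2-dioxaborolan-2-yl)phenoxy]-4H-chromen-4-one
Conditions: B2pin2, PdCl2(dppf) (cat.), KOAc, 1,4-dioxane, 90 °C
Reagents that add atoms: bis(pinacolato)diboron, CC1(C)OB(OC1(C)C)B1OC(C)(C)C(C)(C)O1
Why: Miyaura borylation (oxidative addition of the aryl bromide to zerovalent palladium, acetate-assisted transmetalation with the diboron, reductive elimination), to which the flavone and the benzyl ethers are inert.

**Step 7**
Reactants: 13 2',4',6'-trihydroxyacetophenone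
Product: 14 1-[2,4-bis(benzyloxy)-6-hydroxyphenyl]ethan-1-one
Conditions: BnBr (2.0 equiv), K2CO3, DMF, rt
Reagents that add atoms: benzyl bromide, BrCc1ccccc1
Why: Selective Williamson O-benzylation, in which the one hydroxyl that stays hydrogen-bonded to the acetyl carbonyl is the least reactive and remains free.

**Step 8**
Reactants: 14 1-[2,4-bis(benzyloxy)-6-hydroxyphenyl]ethan-1-one
Product: 16 5,7-bis(benzyloxy)-4H-chromen-4-one, via dimethylamino enone 15 (not isolated)
Conditions: Me2NCH(OMe)2, toluene, 100 °C; conc. HCl, CH2Cl2, 40 °C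
Reagents that add atoms: N,N-dimethylformamide dimethyl acetal, COC(OC)N(C)C
Why: Enaminone formation by condensation of the methyl ketone with the amide acetal, then acid-promoted 6-endo addition–elimination of the phenol with loss of dimethylamine, the standard chromone synthesis.

**Step 9**
Reactants: 12 5,7-bis(benzyloxy)-2-(4-methoxyphenyl)-8-[4-(4,4,5,5-tetramethyl-1,3,2-dioxaborolan-2-yl)phenoxy]-4H-chromen-4-one; 16 5,7-bis(benzyloxy)-4H-chromen-4-one
Product: 17 5,7-bis(benzyloxy)-8-{4-[5,7-bis(benzyloxy)-4-oxo-4H-chromen-2-yl]phenoxy}-2-(4-methoxyphenyl)-4H-chromen-4-one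
Conditions: Pd(OCOCF3)2 (cat.), 5-nitro-1,10-phenanthroline (cat.), DMSO, O2 (1 atm), 100 °C; 16 in excess
Reagents that add atoms: none
Why: Oxidative boron-Heck coupling, in which the aryl group is transferred from boron to divalent palladium, inserts across the chromone C2=C3 bond with aryl at C2, and β-hydride elimination through the palladium enolate gives the flavone while O2 reoxidizes the metal.

**Step 10**
Reactants: 17 5,7-bis(benzyloxy)-8-{4-[5,7-bis(benzyloxy)-4-oxo-4H-chromen-2-yl]phenoxy}-2-(4-methoxyphenyl)-4H-chromen-4-one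
Product: 18 8-[4-(5,7-dihydroxy-4-oxo-4H-chromen-2-yl)phenoxy]-5,7-dihydroxy-2-(4-methoxyphenyl)-4H-chromen-4-one (CNP0295851.0)
Conditions: H2 (1 atm), Pd/C, THF–MeOH, rt
Reagents that add atoms: none
Why: Catalytic hydrogenolysis of the four benzyl aryl ethers, under which the conjugated flavone C2=C3 bonds, the diaryl ether and the methyl ether are expected to persist.

**Compound list**
1 | 4-bromophenol | Oc1ccc(Br)cc1 | starting material
2 | methyl 4-chloroacetoacetate | COC(=O)CC(=O)CCl | starting material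
3 | methyl 4-(4-bromophenoxy)-3-oxobutanoate | COC(=O)CC(=O)COc1ccc(Br)cc1 | intermediate
4 | 3-(4-methoxyphenyl)propiolic acid | COc1ccc(C#CC(=O)O)cc1 | starting material
5 | 3-(4-methoxyphenyl)prop-2-ynoyl chloride | COc1ccc(C#CC(=O)Cl)cc1 | intermediate
6 | methyl 2-[(4-bromophenoxy)acetyl]-5-(4-methoxyphenyl)-3-oxopent-4-ynoate | COC(=O)C(C(=O)COc1ccc(Br)cc1)C(=O)C#Cc1ccc(OC)cc1 | intermediate (not isolated)
7 | methyl 2-[(4-bromophenoxy)methyl]-6-(4-methoxyphenyl)-4-oxo-4H-pyran-3-carboxylate | COC(=O)c1c(COc2ccc(Br)cc2)oc(-c2ccc(OC)cc2)cc1=O | intermediate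
8 | ethyl acetate | CCOC(C)=O | starting material
9 | methyl 2-[1-(4-bromophenoxy)-2-oxopropyl]-6-(4-methoxyphenyl)-4-oxo-4H-pyran-3-carboxylate (racemic methine, present as its lithium enolate) | COC(=O)c1c(C(Oc2ccc(Br)cc2)C(C)=O)oc(-c2ccc(OC)cc2)cc1=O | intermediate (not isolated)
10 | 8-(4-bromophenoxy)-5,7-dihydroxy-2-(4-methoxyphenyl)-4H-chromen-4-one | COc1ccc(-c2cc(=O)c3c(O)cc(O)c(Oc4ccc(Br)cc4)c3o2)cc1 | intermediate
11 | 5,7-bis(benzyloxy)-8-(4-bromophenoxy)-2-(4-methoxyphenyl)-4H-chromen-4-one | COc1ccc(-c2cc(=O)c3c(OCc4ccccc4)cc(OCc4ccccc4)c(Oc4ccc(Br)cc4)c3o2)cc1 | intermediate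
12 | 5,7-bis(benzyloxy)-2-(4-methoxyphenyl)-8-[4-(4,4,5,5-tetramethyl-1,3,2-dioxaborolan-2-yl)phenoxy]-4H-chromen-4-one | COc1ccc(-c2cc(=O)c3c(OCc4ccccc4)cc(OCc4ccccc4)c(Oc4ccc(B5OC(C)(C)C(C)(C)O5)cc4)c3o2)cc1 | intermediate
13 | 2',4',6'-trihydroxyacetophenone | CC(=O)c1c(O)cc(O)cc1O | starting material
14 | 1-[2,4-bis(benzyloxy)-6-hydroxyphenyl]ethan-1-one | CC(=O)c1c(O)cc(OCc2ccccc2)cc1OCc1ccccc1 | intermediate
15 | (E)-1-[2,4-bis(benzyloxy)-6-hydroxyphenyl]-3-(dimethylamino)prop-2-en-1-one | CN(C)/C=C/C(=O)c1c(O)cc(OCc2ccccc2)cc1OCc1ccccc1 | intermediate (not isolated)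
16 | 5,7-bis(benzyloxy)-4H-chromen-4-one | O=c1ccoc2cc(OCc3ccccc3)cc(OCc3ccccc3)c12 | intermediate
17 | 5,7-bis(benzyloxy)-8-{4-[5,7-bis(benzyloxy)-4-oxo-4H-chromen-2-yl]phenoxy}-2-(4-methoxyphenyl)-4H-chromen-4-one | COc1ccc(-c2cc(=O)c3c(OCc4ccccc4)cc(OCc4ccccc4)c(Oc4ccc(-c5cc(=O)c6c(OCc7ccccc7)cc(OCc7ccccc7)cc6o5)cc4)c3o2)cc1 | intermediate
18 | 8-[4-(5,7-dihydroxy-4-oxo-4H-chromen-2-yl)phenoxy]-5,7-dihydroxy-2-(4-methoxyphenyl)-4H-chromen-4-one | COc1ccc(-c2cc(=O)c3c(O)cc(O)c(Oc4ccc(-c5cc(=O)c6c(O)cc(O)cc6o5)cc4)c3o2)cc1 | target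

**Step count**
Total: 10 steps. Longest linear sequence: 7 steps (steps 1, 3, 4, 5, 6, 9, 10).

**Steps most likely to fail**

1. Step 4. The stabilized dienolate may be too weak a nucleophile for ethyl acetate, or be consumed by proton transfer. The amide base may add to the pyranone and open it. After acylation the enolate oxygen, not the methyl carbon, may attack the C3 ester and give a fused lactone in place of ring A.
Fallback with known chemistry, leaving from 14 and 1 and rejoining at 11: ketone 14 is condensed with 4-methoxybenzaldehyde (KOH, EtOH, Claisen–Schmidt) to (E)-1-[2,4-bis(benzyloxy)-6-hydroxyphenyl]-3-(4-methoxyphenyl)prop-2-en-1-one F1. This is oxidatively cyclized (I2 cat., DMSO, 120 °C) to 5,7-bis(benzyloxy)-2-(4-methoxyphenyl)-4H-chromen-4-one F2. Electrophilic iodination at C8 (N-iodosuccinimide, CF3CO2H cat., MeCN) should give 5,7-bis(benzyloxy)-8-iodo-2-(4-methoxyphenyl)-4H-chromen-4-one F3. An Ullmann ether coupling of F3 with 4-bromophenol 1 (CuI, N,N-dimethylglycine, Cs2CO3, dioxane, 90 °C; the C–I bond reacts ahead of C–Br) then delivers 11.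

2. Step 9. Transfer of the aryl group from the pinacol boronate to divalent palladium may be slow beside protodeboronation and oxidative homocoupling. Insertion into the electron-rich chromone may be sluggish, or the sequence may stop before β-hydride elimination.
Fallback with known chemistry, leaving from 11 and 14 and rejoining at 17: bromide 11 is hydroxycarbonylated (Pd(OAc)2, 1,1'-bis(diphenylphosphino)ferrocene, CO 1 atm, K2CO3, H2O, DMF, 80 °C) to 4-{[5,7-bis(benzyloxy)-2-(4-methoxyphenyl)-4-oxo-4H-chromen-8-yl]oxy}benzoic acid F4. Esterification with the free phenol of 14 (EDC·HCl, DMAP, CH2Cl2) gives 2-acetyl-3,5-bis(benzyloxy)phenyl 4-{[5,7-bis(benzyloxy)-2-(4-methoxyphenyl)-4-oxo-4H-chromen-8-yl]oxy}benzoate F5. Baker–Venkataraman rearrangement (LiN(SiMe3)2, THF, –20 °C to rt) gives 1-[2,4-bis(benzyloxy)-6-hydroxyphenyl]-3-(4-{[5,7-bis(benzyloxy)-2-(4-methoxyphenyl)-4-oxo-4H-chromen-8-yl]oxy}phenyl)propane-1,3-dione F6. Acid-catalysed cyclodehydration (p-TsOH cat., toluene, reflux) closes the second pyranone ring to 17.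

3. Step 3. Acylation may occur on oxygen or on the aryloxy-bearing carbon of 3. The enolate or pyridine may add to the alkynoyl chloride in conjugate fashion. The enol may close 5-exo to an alkylidene furanone in place of the pyranone.
Fallback, leaving from 5 and 1 and rejoining at 7, with the ether bond made after the ring: methyl acetoacetate is acylated and cyclized with 5 (MgCl2, pyridine, CH2Cl2; then DBU cat.) to methyl 6-(4-methoxyphenyl)-2-methyl-4-oxo-4H-pyran-3-carboxylate F7. Wohl–Ziegler bromination of the 2-methyl group (N-bromosuccinimide, AIBN, PhCF3, 80 °C) gives methyl 2-(bromomethyl)-6-(4-methoxyphenyl)-4-oxo-4H-pyran-3-carboxylate F8. Williamson etherification of F8 with 4-bromophenol 1 (K2CO3, acetone, rt) gives 7.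

**Further compounds**
F1 | step 4 | (E)-1-[2,4-bis(benzyloxy)-6-hydroxyphenyl]-3-(4-methoxyphenyl)prop-2-en-1-one | COc1ccc(/C=C/C(=O)c2c(O)cc(OCc3ccccc3)cc2OCc2ccccc2)cc1
F2 | step 4 | 5,7-bis(benzyloxy)-2-(4-methoxyphenyl)-4H-chromen-4-one | COc1ccc(-c2cc(=O)c3c(OCc4ccccc4)cc(OCc4ccccc4)cc3o2)cc1
F3 | step 4 | 5,7-bis(benzyloxy)-8-iodo-2-(4-methoxyphenyl)-4H-chromen-4-one | COc1ccc(-c2cc(=O)c3c(OCc4ccccc4)cc(OCc4ccccc4)c(I)c3o2)cc1
F4 | step 9 | 4-{[5,7-bis(benzyloxy)-2-(4-methoxyphenyl)-4-oxo-4H-chromen-8-yl]oxy}benzoic acid | COc1ccc(-c2cc(=O)c3c(OCc4ccccc4)cc(OCc4ccccc4)c(Oc4ccc(C(=O)O)cc4)c3o2)cc1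
F5 | step 9 | 2-acetyl-3,5-bis(benzyloxy)phenyl 4-{[5,7-bis(benzyloxy)-2-(4-methoxyphenyl)-4-oxo-4H-chromen-8-yl]oxy}benzoate | COc1ccc(-c2cc(=O)c3c(OCc4ccccc4)cc(OCc4ccccc4)c(Oc4ccc(C(=O)Oc5cc(OCc6ccccc6)cc(OCc6ccccc6)c5C(C)=O)cc4)c3o2)cc1
F6 | step 9 | 1-[2,4-bis(benzyloxy)-6-hydroxyphenyl]-3-(4-{[5,7-bis(benzyloxy)-2-(4-methoxyphenyl)-4-oxo-4H-chromen-8-yl]oxy}phenyl)propane-1,3-dione | COc1ccc(-c2cc(=O)c3c(OCc4ccccc4)cc(OCc4ccccc4)c(Oc4ccc(C(=O)CC(=O)c5c(O)cc(OCc6ccccc6)cc5OCc7ccccc7)cc4)c3o2)cc1
F7 | step 3 | methyl 6-(4-methoxyphenyl)-2-methyl-4-oxo-4H-pyran-3-carboxylate | COC(=O)c1c(C)oc(-c2ccc(OC)cc2)cc1=O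
F8 | step 3 | methyl 2-(bromomethyl)-6-(4-methoxyphenyl)-4-oxo-4H-pyran-3-carboxylate | COC(=O)c1c(CBr)oc(-c2ccc(OC)cc2)cc1=O
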